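**Retrosynthetic overview**
1. Target 20 ⇒ allylic α-keto ester 18 by ring-closing carbonyl–olefin metathesis, which closes the butenolide C=C of half A and expels acetone.
2. 18 ⇒ ester C–O bond between allylic alcohol 3 (half A, carbinol already R) and α-keto acid 17 (half B); this C–O bond becomes the butenolide ring oxygen.
3. 17 ⇒ α-methylene lactone 13 plus a pyruvate enol equivalent; 13 ⇒ oxidative lactonisation (C–O) of diol 11, which comes from ketone 5 through 7 and 8.
4. 3 and 4 (the precursor of 5) ⇒ the two diastereomers from Cope rearrangement of (R)-germacrol 2 ⇒ CBS reduction of achiral germacrone 1.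
5. Ring order: both cyclohexanes (one Cope thermolysis) → cis-lactone of half B → butenolide of half A (last).

Assumption: the SMILES is taken literally. The butenolide half is (5R,6R,7aR) and the saturated-lactone half is (3S,3aR,5S,6S,7aR) in benzofuranone numbering, so the two cyclohexane cores are enantiomeric at the methyl/vinyl and isopropenyl carbons while both carbinol carbons are R. Germacrone and pyruvic acid are taken as commercial.

Steps 2 and 3 are one thermolysis and one chromatography; each isolated diastereomer is given its own step.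

**Step 1**
Reactants: 1 germacrone
Product: 2 (1R,3E,7E)-3,7-dimethyl-10-(propan-2-ylidene)cyclodeca-3,7-dien-1-ol
Conditions: (S)-2-methyl-CBS-oxazaborolidine (10 mol%), catecholborane (1.5 equiv), PhMe, −78 °C; aq. NaOH work-up
Reagents that add atoms: none
Why: Corey–Bakshi–Shibata reduction; the catalyst differentiates the fully substituted alkenyl flank (large) from the CH2 flank (small) of the achiral enone, so the 1R carbinol is set by the catalyst alone (sense predicted by the usual model, to be confirmed by Mosher analysis), and catecholborane at −78 °C leaves the trisubstituted olefins alone.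

**Step 2**
Reactants: 2 (1R,3E,7E)-3,7-dimethyl-10-(propan-2-ylidene)cyclodeca-3,7-dien-1-ol
Product: 3 (1R,4R,5R)-5-ethenyl-5-methyl-4-(prop-1-en-2-yl)-2-(propan-2-ylidene)cyclohexan-1-ol
Conditions: PhMe (0.05 M), BHT (cat.), base-washed sealed tube, 170 °C; SiO2 chromatography (first diastereomer)
Reagents that add atoms: none
Why: Thermal Cope rearrangement through a chair transition state of the E,E-cyclodeca-1,5-diene gives the trans-divinyl pattern (methyl cis to isopropenyl); the ring conformer that places the untouched 1R hydroxyl pseudo-equatorial gives the 4R,5R core, so 3 is a single enantiomer and serves half A.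

**Step 3**
Reactants: 2 (1R,3E,7E)-3,7-dimethyl-10-(propan-2-ylidene)cyclodeca-3,7-dien-1-ol
Product: 4 (1R,4S,5S)-5-ethenyl-5-methyl-4-(prop-1-en-2-yl)-2-(propan-2-ylidene)cyclohexan-1-ol
Conditions: same thermolysis as step 2 (PhMe, BHT, sealed tube, 170 °C); SiO2 chromatography (second diastereomer)
Reagents that add atoms: none
Why: The same Cope rearrangement through the enantiomeric crossed ring conformer (hydroxyl pseudo-axial in the chair transition state) gives the 4S,5S core with the same trans-divinyl pattern; because the 1R carbinol is untouched, 4 is a diastereomer of 3, separable on silica and a single enantiomer, and serves half B.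

**Step 4**
Reactants: 4 (1R,4S,5S)-5-ethenyl-5-methyl-4-(prop-1-en-2-yl)-2-(propan-2-ylidene)cyclohexan-1-ol
Product: 5 (4S,5S)-5-ethenyl-5-methyl-4-(prop-1-en-2-yl)-2-(propan-2-ylidene)cyclohexan-1-one
Conditions: MnO2 (15 equiv), CH2Cl2, 25 °C
Reagents that add atoms: none
Why: Allylic alcohol oxidation with MnO2 leaves the isolated olefins alone; the carbinol has served as the resolving handle and the 4S,5S centres are unaffected.

**Step 5**
Reactants: 5 (4S,5S)-5-ethenyl-5-methyl-4-(prop-1-en-2-yl)-2-(propan-2-ylidene)cyclohexan-1-one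
Product: 7 (2R,4S,5S)-5-ethenyl-5-methyl-2,4-di(prop-1-en-2-yl)cyclohexan-1-one, via potassium dienolate 6 (not isolated)
Conditions: KOt-Bu (1.5 equiv), t-BuOH–THF, 25 °C; inverse quench into cold 10% aq. AcOH; used crude
Reagents that add atoms: none
Why: Base-mediated deconjugation (the pulegone-to-isopulegone manoeuvre): reversible γ-deprotonation gives the extended dienolate and kinetic axial protonation at the α-carbon places the isopropenyl group equatorial (2R), which is also the more stable epimer; any unchanged 5 is reduced back to allylic alcohol 4 in step 6, separated there and recycled.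

**Step 6**
Reactants: 7 (2R,4S,5S)-5-ethenyl-5-methyl-2,4-di(prop-1-en-2-yl)cyclohexan-1-one
Product: 8 (1R,2R,4S,5S)-5-ethenyl-5-methyl-2,4-di(prop-1-en-2-yl)cyclohexan-1-ol
Conditions: LiBH(s-Bu)3 (1.3 equiv), THF, −78 °C; H2O
Reagents that add atoms: none
Why: Bulky-hydride ketone reduction; the axial trajectory is blocked by the syn-axial methyl at C5, so hydride enters equatorially and gives the axial 1R alcohol cis to the C2 isopropenyl group.

**Step 7**
Reactants: 8 (1R,2R,4S,5S)-5-ethenyl-5-methyl-2,4-di(prop-1-en-2-yl)cyclohexan-1-ol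
Product: 11 2-[(1R,2R,4S,5S)-4-ethenyl-2-hydroxy-4-methyl-5-(prop-1-en-2-yl)cyclohexyl]prop-2-en-1-ol, via dilithio alkoxide 9 (not isolated), via cyclic boronate 10 (not isolated)
Conditions: n-BuLi (2.4 equiv), TMEDA, Et2O–hexane, 0 to 25 °C; B(OMe)3, −78 °C; NaOH, H2O2, 0 °C
Reagents that add atoms: hydrogen peroxide, OO
Why: Alkoxide-directed allylic lithiation (isopulegol-type dianion) selects the methyl of the isopropenyl group next to the alkoxide; the symmetrical allyl anion is trapped on boron and the C–B bond is oxidised, with no stereocentre touched.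

**Step 8**
Reactants: 11 2-[(1R,2R,4S,5S)-4-ethenyl-2-hydroxy-4-methyl-5-(prop-1-en-2-yl)cyclohexyl]prop-2-en-1-ol
Product: 13 (3aR,5S,6S,7aR)-6-ethenyl-6-methyl-3-methylidene-5-(prop-1-en-2-yl)hexahydro-1-benzofuran-2(3H)-one, via lactol 12 (not isolated)
Conditions: MnO2 (25 equiv), CH2Cl2, 25 °C
Reagents that add atoms: none
Why: Oxidative lactonisation of a 2-methylene-1,4-diol: MnO2 oxidises the allylic primary alcohol to the enal, the secondary hydroxyl closes to the lactol and this is oxidised again, forming the cis-fused lactone C–O bond with all centres intact.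

**Step 9**
Reactants: 13 (3aR,5S,6S,7aR)-6-ethenyl-6-methyl-3-methylidene-5-(prop-1-en-2-yl)hexahydro-1-benzofuran-2(3H)-one; 14 pyruvic acid
Product: 17 4-[(3S,3aR,5S,6S,7aR)-6-ethenyl-6-methyl-2-oxo-5-(prop-1-en-2-yl)octahydro-1-benzofuran-3-yl]-2-oxobutanoic acid, via bis-silyl enol ether 15 (not isolated), via silyl ketene acetal 16 (not isolated)
Conditions: 14, Me3SiCl (2.2 equiv), Et3N, Et2O, 0 to 25 °C, filter under Ar, concentrate; then 13, Me3SiOTf (10 mol%), CH2Cl2, −78 °C; aq. citric acid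
Reagents that add atoms: none
Why: Mukaiyama–Michael addition of the silyl enol ether of pyruvate to the α-methylene lactone; the silyl ketene acetal is protonated on work-up from the convex face of the cis-fused bicycle (the face of the two ring-fusion hydrogens), which sets C3 as S with the side chain on the concave face.

**Step 10**
Reactants: 17 4-[(3S,3aR,5S,6S,7aR)-6-ethenyl-6-methyl-2-oxo-5-(prop-1-en-2-yl)octahydro-1-benzofuran-3-yl]-2-oxobutanoic acid; 3 (1R,4R,5R)-5-ethenyl-5-methyl-4-(prop-1-en-2-yl)-2-(propan-2-ylidene)cyclohexan-1-ol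
Product: 18 (1R,4R,5R)-5-ethenyl-5-methyl-4-(prop-1-en-2-yl)-2-(propan-2-ylidene)cyclohexyl 4-[(3S,3aR,5S,6S,7aR)-6-ethenyl-6-methyl-2-oxo-5-(prop-1-en-2-yl)octahydro-1-benzofuran-3-yl]-2-oxobutanoate
Conditions: DCC (1.2 equiv), DMAP (10 mol%), CH2Cl2, 0 to 25 °C
Reagents that add atoms: none
Why: Steglich esterification joins the two halves through the C–O bond that becomes the butenolide ring oxygen; only the O–H bond of 3 is broken, so its carbinol centre is retained.

**Step 11**
Reactants: 18 (1R,4R,5R)-5-ethenyl-5-methyl-4-(prop-1-en-2-yl)-2-(propan-2-ylidene)cyclohexyl 4-[(3S,3aR,5S,6S,7aR)-6-ethenyl-6-methyl-2-oxo-5-(prop-1-en-2-yl)octahydro-1-benzofuran-3-yl]-2-oxobutanoate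
Product: 20 (5R,6R,7aR)-6-ethenyl-3-{2-[(3S,3aR,5S,6S,7aR)-6-ethenyl-6-methyl-2-oxo-5-(prop-1-en-2-yl)octahydro-1-benzofuran-3-yl]ethyl}-6-methyl-5-(prop-1-en-2-yl)-5,6,7,7a-tetrahydro-1-benzofuran-2(4H)-one, via oxetane 19 (not isolated)
Conditions: FeCl3 (10 mol%), ClCH2CH2Cl, 4 Å MS, 0 to 25 °C
Reagents that add atoms: none
Why: Proposed new method: ring-closing carbonyl–olefin metathesis of an ester-tethered α-keto ester with a tetrasubstituted isopropylidene olefin to give a butenolide; FeCl3 chelates the 1,2-dicarbonyl, the electron-rich ring olefin carbon attacks the ketone carbon (five-membered closure, cationic character on the CMe2 carbon), oxetane 19 forms and cycloreverts to the conjugated lactone and acetone, while the vinyl and isopropenyl groups are far less nucleophilic and the carbinol centre is not involved; the closest known reaction types are the FeCl3-catalysed ring-closing carbonyl–olefin metathesis of aryl ketones and β-keto esters with prenyl-type olefins and the Lewis-acid intramolecular carbonyl-ene closure of unsaturated α-keto esters to α-hydroxy lactones, and to my knowledge the metathesis has not been shown for α-keto esters tethered through the ester oxygen or for lactone formation.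

**Compound list**
1 | germacrone, (3E,7E)-3,7-dimethyl-10-(propan-2-ylidene)cyclodeca-3,7-dien-1-one | C/C1=C\CC/C(C)=C/CC(=C(C)C)C(=O)C1 | starting material
2 | (1R,3E,7E)-3,7-dimethyl-10-(propan-2-ylidene)cyclodeca-3,7-dien-1-ol | C/C1=C\CC/C(C)=C/CC(=C(C)C)[C@H](O)C1 | intermediate
3 | (1R,4R,5R)-5-ethenyl-5-methyl-4-(prop-1-en-2-yl)-2-(propan-2-ylidene)cyclohexan-1-ol | C=C[C@@]1(C)C[C@@H](O)C(=C(C)C)C[C@@H]1C(=C)C | intermediate
4 | (1R,4S,5S)-5-ethenyl-5-methyl-4-(prop-1-en-2-yl)-2-(propan-2-ylidene)cyclohexan-1-ol | O[C@@H]1C[C@@](C)(C=C)[C@H](C(=C)C)CC1=C(C)C | intermediate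
5 | (4S,5S)-5-ethenyl-5-methyl-4-(prop-1-en-2-yl)-2-(propan-2-ylidene)cyclohexan-1-one | O=C1C[C@@](C)(C=C)[C@H](C(=C)C)CC1=C(C)C | intermediate
6 | potassium (4S,5S)-5-ethenyl-5-methyl-2,4-di(prop-1-en-2-yl)cyclohex-1-en-1-olate (extended dienolate of 5) | [K+].[O-]C=1C[C@@](C)(C=C)[C@H](C(=C)C)CC=1C(=C)C | intermediate
7 | (2R,4S,5S)-5-ethenyl-5-methyl-2,4-di(prop-1-en-2-yl)cyclohexan-1-one | O=C1C[C@@](C)(C=C)[C@H](C(=C)C)C[C@@H]1C(=C)C | intermediate
8 | (1R,2R,4S,5S)-5-ethenyl-5-methyl-2,4-di(prop-1-en-2-yl)cyclohexan-1-ol | O[C@@H]1C[C@@](C)(C=C)[C@H](C(=C)C)C[C@@H]1C(=C)C | intermediate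
9 | dilithium derivative of 8 (lithium alkoxide at C1, allyllithium at the methyl carbon of the C2 isopropenyl group) | [Li]O[C@@H]1C[C@@](C)(C=C)[C@H](C(=C)C)C[C@@H]1C(=C)C[Li] | intermediate
10 | cyclic methyl boronate (2-methoxy-1,2-oxaborinane ring; boron bonded to the C1 oxygen and to the allylic CH2) | COB1O[C@@H]2C[C@@](C)(C=C)[C@H](C(=C)C)C[C@@H]2C(=C)C1 | intermediate
11 | 2-[(1R,2R,4S,5S)-4-ethenyl-2-hydroxy-4-methyl-5-(prop-1-en-2-yl)cyclohexyl]prop-2-en-1-ol | O[C@@H]1C[C@@](C)(C=C)[C@H](C(=C)C)C[C@@H]1C(=C)CO | intermediate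
12 | (3aR,5S,6S,7aR)-6-ethenyl-6-methyl-3-methylidene-5-(prop-1-en-2-yl)octahydro-1-benzofuran-2-ol (lactol, anomer mixture) | C=C1C(O)O[C@@H]2C[C@@](C)(C=C)[C@H](C(=C)C)C[C@H]12 | intermediate
13 | (3aR,5S,6S,7aR)-6-ethenyl-6-methyl-3-methylidene-5-(prop-1-en-2-yl)hexahydro-1-benzofuran-2(3H)-one | C=C1C(=O)O[C@@H]2C[C@@](C)(C=C)[C@H](C(=C)C)C[C@H]12 | intermediate
14 | pyruvic acid (2-oxopropanoic acid) | CC(=O)C(=O)O | starting material
15 | trimethylsilyl 2-[(trimethylsilyl)oxy]prop-2-enoate | C=C(O[Si](C)(C)C)C(=O)O[Si](C)(C)C | intermediate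
16 | trimethylsilyl 4-{(3aR,5S,6S,7aR)-6-ethenyl-6-methyl-5-(prop-1-en-2-yl)-2-[(trimethylsilyl)oxy]-3a,4,5,6,7,7a-hexahydro-1-benzofuran-3-yl}-2-oxobutanoate | C[Si](C)(C)OC(=O)C(=O)CCC1=C(O[Si](C)(C)C)O[C@@H]2C[C@@](C)(C=C)[C@H](C(=C)C)C[C@H]12 | intermediate
17 | 4-[(3S,3aR,5S,6S,7aR)-6-ethenyl-6-methyl-2-oxo-5-(prop-1-en-2-yl)octahydro-1-benzofuran-3-yl]-2-oxobutanoic acid | OC(=O)C(=O)CC[C@@H]1C(=O)O[C@@H]2C[C@@](C)(C=C)[C@H](C(=C)C)C[C@H]12 | intermediate
18 | (1R,4R,5R)-5-ethenyl-5-methyl-4-(prop-1-en-2-yl)-2-(propan-2-ylidene)cyclohexyl ester of 17 | C=C[C@@]1(C)C[C@@H](OC(=O)C(=O)CC[C@@H]2C(=O)O[C@@H]3C[C@@](C)(C=C)[C@H](C(=C)C)C[C@H]23)C(=C(C)C)C[C@@H]1C(=C)C | intermediate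
19 | oxetane from addition of the ketone C=O of 18 across the isopropylidene C=C (oxetane fused to the new lactone ring, spiro on the cyclohexane; the two new oxetane centres unassigned) | C=C[C@@]1(C)C[C@H]2OC(=O)C3(CC[C@@H]4C(=O)O[C@@H]5C[C@@](C)(C=C)[C@H](C(=C)C)C[C@H]45)OC(C)(C)C23C[C@@H]1C(=C)C | intermediate
20 | (5R,6R,7aR)-6-ethenyl-3-{2-[(3S,3aR,5S,6S,7aR)-6-ethenyl-6-methyl-2-oxo-5-(prop-1-en-2-yl)octahydro-1-benzofuran-3-yl]ethyl}-6-methyl-5-(prop-1-en-2-yl)-5,6,7,7a-tetrahydro-1-benzofuran-2(4H)-one | C=C[C@@]1(C)C[C@H]2OC(=O)C(CC[C@@H]3C(=O)O[C@@H]4C[C@@](C)(C=C)[C@H](C(=C)C)C[C@H]34)=C2C[C@@H]1C(=C)C | target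

**Step count and risks**
Total steps: 11 numbered steps; steps 2 and 3 are one thermolysis, so there are 10 laboratory operations. Longest linear sequence: 10 steps (steps 1 and 3 to 11: 1 → 2 → 4 → 5 → 7 → 8 → 11 → 13 → 17 → 18 → 20); alcohol 3 from step 2 enters at step 10 without further steps. The ratio of 3 to 4 from the thermolysis is not known in advance. The transition state with the hydroxyl pseudo-equatorial (leading to 3) may be somewhat favoured, in which case 4 limits the throughput of the longer branch.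

The three steps most likely to fail:

Step 11 (the proposed new step). The Lewis acid may instead ionise the allylic keto ester or stop at a carbonyl-ene product, and the ester must reach the lactone-like conformation for closure. The fallback sets out from 3 and 17 and returns at 20, building the butenolide by aldol chemistry. Alcohol 3 is oxidised with MnO2 to (4R,5R)-5-ethenyl-5-methyl-4-(prop-1-en-2-yl)-2-(propan-2-ylidene)cyclohexan-1-one F1. Retro-aldol cleavage (KOH, aqueous EtOH, reflux, as pulegone gives 3-methylcyclohexanone) removes the isopropylidene group as acetone and gives (3R,4R)-3-ethenyl-3-methyl-4-(prop-1-en-2-yl)cyclohexan-1-one F2. Acid 17 is methylated with Me3SiCHN2 to the methyl ester of 17 F3. A TiCl4/n-Bu3N crossed aldol of F2, through its less hindered α-carbon, onto the keto group of F3 gives the aldol adduct F4. NaBH4 in MeOH at −20 °C reduces the ring ketone from the face away from the axial methyl to the diol ester F5. TsOH in refluxing benzene lactonises and dehydrates F5 to the cis-butenolide, the 7a-epimer of 20 F6. DBU in CH2Cl2 at 25 °C then epimerises the acidic γ-position to the more stable isomer with the ring oxygen equatorial, which is 20.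

Step 9. The captodative silyl enol ether is a weak nucleophile and the lactone a modest acceptor. The fallback sets out from 13 and returns at 17, using a soft stabilised carbanion. Commercial diethyl oxalacetate sodium salt (NaC8H11O5) in EtOH at 25 °C adds to 13 to give the oxalacetate Michael adduct F7. The transient lactone enolate is protonated by ethanol from the convex face, and the weakly basic oxalacetate enolate does not re-enolise the lactone, so C3 is again S. Krapcho dealkoxycarbonylation (LiCl, wet DMSO, 130 °C) gives the ethyl ester of 17 F8. LiOH (1.05 equiv) in THF–H2O at 0 °C, followed by acidification to pH 2 (any opened lactone recloses), gives 17.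

Step 7. The organolithium base may also attack the second isopropenyl group or the allylic ring C–H. The fallback sets out from 8 and returns at 11, replacing directed deprotonation by an ene-type allylic oxidation. SeO2 (0.5 equiv) and t-BuOOH in CH2Cl2 at 25 °C hydroxylate the isopropenyl methyl to give 11, accompanied by some lactol 12. Both are carried into step 8, and 13 is separated from products of oxidation at the other isopropenyl group.

**Further compounds**
F1 | step 11 | (4R,5R)-5-ethenyl-5-methyl-4-(prop-1-en-2-yl)-2-(propan-2-ylidene)cyclohexan-1-one | C=C[C@@]1(C)CC(=O)C(=C(C)C)C[C@@H]1C(=C)C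
F2 | step 11 | (3R,4R)-3-ethenyl-3-methyl-4-(prop-1-en-2-yl)cyclohexan-1-one | C=C[C@@]1(C)CC(=O)CC[C@@H]1C(=C)C
F3 | step 11 | methyl 4-[(3S,3aR,5S,6S,7aR)-6-ethenyl-6-methyl-2-oxo-5-(prop-1-en-2-yl)octahydro-1-benzofuran-3-yl]-2-oxobutanoate | COC(=O)C(=O)CC[C@@H]1C(=O)O[C@@H]2C[C@@](C)(C=C)[C@H](C(=C)C)C[C@H]12
F4 | step 11 | methyl 2-[(4R,5R)-4-ethenyl-4-methyl-2-oxo-5-(prop-1-en-2-yl)cyclohexyl]-4-[(3S,3aR,5S,6S,7aR)-6-ethenyl-6-methyl-2-oxo-5-(prop-1-en-2-yl)octahydro-1-benzofuran-3-yl]-2-hydroxybutanoate (mixture at the two new centres) | C=C[C@@]1(C)CC(=O)C(C[C@@H]1C(=C)C)C(O)(C(=O)OC)CC[C@@H]2C(=O)O[C@@H]3C[C@@](C)(C=C)[C@H](C(=C)C)C[C@H]23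
F5 | step 11 | methyl 2-[(4R,5R)-4-ethenyl-2-hydroxy-4-methyl-5-(prop-1-en-2-yl)cyclohexyl]-4-[(3S,3aR,5S,6S,7aR)-6-ethenyl-6-methyl-2-oxo-5-(prop-1-en-2-yl)octahydro-1-benzofuran-3-yl]-2-hydroxybutanoate (mixture at the new centres) | C=C[C@@]1(C)CC(O)C(C[C@@H]1C(=C)C)C(O)(C(=O)OC)CC[C@@H]2C(=O)O[C@@H]3C[C@@](C)(C=C)[C@H](C(=C)C)C[C@H]23
F6 | step 11 | (5R,6R,7aS)-6-ethenyl-3-{2-[(3S,3aR,5S,6S,7aR)-6-ethenyl-6-methyl-2-oxo-5-(prop-1-en-2-yl)octahydro-1-benzofuran-3-yl]ethyl}-6-methyl-5-(prop-1-en-2-yl)-5,6,7,7a-tetrahydro-1-benzofuran-2(4H)-one (7a-epimer of 20) | C=C[C@@]1(C)C[C@@H]2OC(=O)C(CC[C@@H]3C(=O)O[C@@H]4C[C@@](C)(C=C)[C@H](C(=C)C)C[C@H]34)=C2C[C@@H]1C(=C)C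
F7 | step 9 | diethyl 2-{[(3S,3aR,5S,6S,7aR)-6-ethenyl-6-methyl-2-oxo-5-(prop-1-en-2-yl)octahydro-1-benzofuran-3-yl]methyl}-3-oxobutanedioate (mixture at the new centre) | CCOC(=O)C(=O)C(C(=O)OCC)C[C@@H]1C(=O)O[C@@H]2C[C@@](C)(C=C)[C@H](C(=C)C)C[C@H]12
F8 | step 9 | ethyl 4-[(3S,3aR,5S,6S,7aR)-6-ethenyl-6-methyl-2-oxo-5-(prop-1-en-2-yl)octahydro-1-benzofuran-3-yl]-2-oxobutanoate | CCOC(=O)C(=O)CC[C@@H]1C(=O)O[C@@H]2C[C@@](C)(C=C)[C@H](C(=C)C)C[C@H]12
F0 | step 7 | none | none
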